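**Retrosynthetic overview**

1. Locants follow longipinane numbering: C1 ring C=O, C2=C3(Me), C4/C11 bridgeheads, C5/C10 the other cyclobutane carbons, C6 CMe2, C7 OTig, C8, C9 OSen. The esters go on last: an Evans–Tishchenko reduction of the 7‑hydroxy‑9‑ketone with tiglaldehyde gives the C7 tiglate and the anti C9 carbinol together, and acylation gives the C9 senecioate. C7–OH comes from a cycloheptenone by catalyst‑controlled conjugate borylation; the C1 enone comes from a C3 tertiary alcohol (dehydration, allylic oxidation).
2. Key disconnection: C6–C7 and C4–C10 are cut together, which takes the tricycle back to monocyclic epoxy ynone 10.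
3. Enabling feature: in 10 the C11 side chain (C10–H beside the C9 ynone carbonyl) and the C5 isopropenyl group are cis on the cyclohexane, and the C3–C4 epoxide lies on the opposite face. The C6 radical can then reach the ynone terminus C7 (seven‑membered ring). Once that ring exists, the only enolisable carbon, C10, sits 1,3‑diaxial over C4 and anti to its C–O bond (four‑membered ring).
4. 10 comes from (E)‑2,5‑dimethylhexa‑1,3,5‑triene and methyl vinyl ketone by a catalytic asymmetric endo Diels–Alder reaction (sets C11 and C5), one‑carbon homologation, ethynylation/oxidation and epoxidation. C7 is later set by a chiral copper catalyst; C3, C4, C9 and C10 are relayed.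
5. Ring order: six‑membered ring (Diels–Alder), then seven‑membered ring (radical 7‑endo‑dig), then four‑membered ring (4‑exo‑tet epoxide opening).

Key step: step 8

**Route**

Step 1
Reactants: 1 2,5-dimethylhex-3-yne-2,5-diol
Product: 2 (E)-2,5-dimethylhex-3-ene-2,5-diol
Conditions: LiAlH4, THF, reflux; then H2O
Reagents that add atoms: none
Why: LiAlH4 reduction of a propargylic alcohol runs by alkoxide-directed trans-hydroalumination, so the alkyne should give the (E)-alkene only.

Step 2
Reactants: 2 (E)-2,5-dimethylhex-3-ene-2,5-diol
Product: 3 (E)-2,5-dimethylhexa-1,3,5-triene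
Conditions: Burgess reagent (2.5 equiv), benzene, 50 °C
Reagents that add atoms: none
Why: Burgess dehydration (syn-elimination through the sulfamate ester) can only remove a methyl hydrogen from each tertiary allylic carbinol, so both ends should become isopropenyl groups while the (E)-alkene is kept and cationic transposition is avoided.

Step 3
Reactants: 3 (E)-2,5-dimethylhexa-1,3,5-triene; 4 but-3-en-2-one (methyl vinyl ketone)
Product: 5 1-[(1R,2S)-4-methyl-2-(prop-1-en-2-yl)cyclohex-3-en-1-yl]ethan-1-one (acetyl cis to isopropenyl)
Conditions: (S)-o-tolyl-CBS-oxazaborolidine·HNTf2 (10 mol%), CH2Cl2, −78 to −40 °C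
Reagents that add atoms: none
Why: Lewis-acid-catalysed Diels–Alder reaction in which the terminal isopropenyl group and the internal methyl group of the diene both direct the acetyl-bearing carbon next to the isopropenyl-bearing carbon (ortho/para rule), the endo transition state of the (E)-diene places acetyl and isopropenyl cis, and the chiral oxazaborolidinium cation shields one face of the bound enone so that the (1R,2S) enantiomer is expected (the antipodal catalyst is used if the sense proves opposite).

Step 4
Reactants: 5 1-[(1R,2S)-4-methyl-2-(prop-1-en-2-yl)cyclohex-3-en-1-yl]ethan-1-one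
Product: 7 2-[cis-4-methyl-2-(prop-1-en-2-yl)cyclohex-3-en-1-yl]propanal (ring configuration of 5; epimers at the chain carbon), via enol ether 6 (not isolated)
Conditions: MeOCH2PPh3Cl, KHMDS, THF, 0 °C; then 1 M HCl, THF, 0 °C
Reagents that add atoms: (methoxymethyl)triphenylphosphonium chloride, COC[P+](c1ccccc1)(c1ccccc1)c1ccccc1.[Cl-] (aldehyde carbon; the methoxy group stays only in 6); water, O
Why: Wittig methoxymethylenation followed by acid hydrolysis of the enol ether is the standard one-carbon homologation of a ketone to an α-branched aldehyde; the new chain stereocentre is uncontrolled but is erased later by enolisation.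

Step 5
Reactants: 7 2-[cis-4-methyl-2-(prop-1-en-2-yl)cyclohex-3-en-1-yl]propanal
Product: 8 4-[cis-4-methyl-2-(prop-1-en-2-yl)cyclohex-3-en-1-yl]pent-1-yn-3-ol (diastereomer mixture in the chain)
Conditions: HC≡CMgBr, THF, −78 to 0 °C; aq. NH4Cl
Reagents that add atoms: ethynylmagnesium bromide, C#C[Mg]Br
Why: Grignard addition of the acetylide to the aldehyde; the carbinol centre is oxidised away in the next step.

Step 6
Reactants: 8 4-[cis-4-methyl-2-(prop-1-en-2-yl)cyclohex-3-en-1-yl]pent-1-yn-3-ol
Product: 9 4-[cis-4-methyl-2-(prop-1-en-2-yl)cyclohex-3-en-1-yl]pent-1-yn-3-one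
Conditions: Dess–Martin periodinane, CH2Cl2, 0 °C to rt
Reagents that add atoms: none
Why: Dess–Martin oxidation of a secondary propargylic alcohol should give the ynone under neutral conditions that leave both alkenes alone.

Step 7
Reactants: 9 4-[cis-4-methyl-2-(prop-1-en-2-yl)cyclohex-3-en-1-yl]pent-1-yn-3-one
Product: 10 4-[1-methyl-5-(prop-1-en-2-yl)-7-oxabicyclo[4.1.0]heptan-4-yl]pent-1-yn-3-one (side chain cis to isopropenyl; epoxide oxygen trans to both)
Conditions: mCPBA (1.05 equiv), CH2Cl2, −20 °C
Reagents that add atoms: mCPBA, OOC(=O)c1cccc(Cl)c1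
Why: Prilezhaev epoxidation is fastest at the electron-rich trisubstituted ring alkene (over the isopropenyl group and the electron-poor ynone) and should occur anti to the allylic isopropenyl group and the cis side chain, which sets C3 and C4 with the oxygen trans to both substituents.

Step 8
Reactants: 10 4-[1-methyl-5-(prop-1-en-2-yl)-7-oxabicyclo[4.1.0]heptan-4-yl]pent-1-yn-3-one
Product: 12 3-hydroxylongipin-7-en-9-one (tricyclic hydroxy enone; C3–OH anti to C10), via epoxy enone 11 (not isolated)
Conditions: Fe(acac)3 (30 mol%), PhSiH3, EtOH/(CH2OH)2, 60 °C, 0.01 M; evaporate; KOt-Bu, t-BuOH/THF, 40 °C; AcOH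
Reagents that add atoms: none
Why: Proposed new method: hydrogen-atom transfer from an iron hydride to the isopropenyl group gives the tertiary C6 radical, which adds to the β-carbon C7 of the ynone in a 7-endo-dig closure of the seven-membered ring, and the vinyl radical then takes a hydrogen atom to give cis-fused cycloheptenone 11; after removal of the silane, KOt-Bu forms the only possible enolate (C9–C10, since the γ-carbon C6 is quaternary), whose C10 opens the epoxide at C4 in a 4-exo-tet closure of the cyclobutane. The closest known reaction types are the iron-mediated hydrogen-atom-transfer-initiated Giese addition of olefins to enones and the base-induced cyclobutane-forming cyclisation of epoxy ketones and epoxy nitriles. C5 and C11 come from step 3, C3 keeps the epoxide configuration, C4 is set by inversion at the epoxide carbon, and C10 is fixed because the enolate carbon already lies in the seven-membered ring and can reach C4 only from the face cis to the C5–C6 bond, so its methyl group must end outside. The selectivities needed are β-attack on the ynone over 6-exo attack (secured by the polarity match of the nucleophilic tertiary radical and by the carbonyl lying inside the forming ring), attack at C4 and not at the tertiary C3, and C- instead of O-alkylation (favoured by the trans-diaxial alignment of C10 with the C4–O bond).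

Step 9
Reactants: 12 3-hydroxylongipin-7-en-9-one
Product: 13 longipina-2,7-dien-9-one
Conditions: Burgess reagent, benzene, 50 °C
Reagents that add atoms: none
Why: Burgess dehydration is a non-ionising syn-elimination that should give mainly the trisubstituted endocyclic C2=C3 alkene (the bridgehead hydrogen at C4 cannot be lost) and avoids the cyclobutylcarbinyl cation that would rearrange the skeleton.

Step 10
Reactants: 13 longipina-2,7-dien-9-one
Product: 14 longipina-2,7-diene-1,9-dione
Conditions: CrO3, 3,5-dimethylpyrazole, CH2Cl2, −20 °C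
Reagents that add atoms: chromium trioxide, O=[Cr](=O)=O
Why: Allylic oxidation with the CrO3–3,5-dimethylpyrazole complex should attack the only allylic methylene (C1), as in the conversion of α-pinene into verbenone, and leave the cycloheptenone alone because its γ-carbon is quaternary.

Step 11
Reactants: 14 longipina-2,7-diene-1,9-dione
Product: 16 7-hydroxylongipin-2-ene-1,9-dione (C7–O on the face toward C4), via boronate 15 (not isolated)
Conditions: CuCl (5 mol%), (R)-1-[(S)-2-(diphenylphosphino)ferrocenyl]ethyldicyclohexylphosphine (5 mol%), NaOt-Bu (10 mol%), B2pin2, MeOH, THF, rt; then NaBO3·4H2O, THF/H2O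
Reagents that add atoms: bis(pinacolato)diboron, CC1(C)OB(OC1(C)C)B1OC(C)(C)C(C)(C)O1 (boryl group of 15 only); sodium perborate, [Na+].[Na+].O[B-]1(O)OO[B-](O)(O)OO1 (oxygen at C7)
Why: Copper-catalysed conjugate borylation should add boron only to the β-carbon of the less substituted cycloheptenone (the β,β-disubstituted bicyclic enone is too hindered), the chiral ferrocenyl diphosphine controls the face because the substrate gives little bias at C7 (the ligand antipode is used if the sense proves opposite), and perborate oxidation replaces boron by oxygen with retention.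

Step 12
Reactants: 16 7-hydroxylongipin-2-ene-1,9-dione; 17 (E)-2-methylbut-2-enal (tiglaldehyde)
Product: 18 9-hydroxy-1-oxolongipin-2-en-7-yl (E)-2-methylbut-2-enoate (C9–OH trans to the C7 ester)
Conditions: SmI2 (30 mol%), THF, −10 °C
Reagents that add atoms: none
Why: Evans–Tishchenko reduction, in which the samarium-bound hemiacetal formed from the C7 hydroxyl and the aldehyde delivers its hydride intramolecularly to C9, should give the 1,3-anti (trans) carbinol and at the same time turn the aldehyde into the C7 tiglate.

Step 13
Reactants: 18 9-hydroxy-1-oxolongipin-2-en-7-yl (E)-2-methylbut-2-enoate; 19 3-methylbut-2-enoyl chloride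
Product: 20 CNP0257816.1 (1-oxo-9-(3-methylbut-2-enoyloxy)longipin-2-en-7-yl (E)-2-methylbut-2-enoate)
Conditions: pyridine, DMAP (cat.), CH2Cl2, 0 °C to rt
Reagents that add atoms: none
Why: DMAP-catalysed acylation of the remaining hindered secondary alcohol; pyridine instead of a trialkylamine is used to avoid vinylketene formation and deconjugation of the senecioyl group.

**Compound list**

1 | 2,5-dimethylhex-3-yne-2,5-diol | CC(C)(O)C#CC(C)(C)O | starting material
2 | (E)-2,5-dimethylhex-3-ene-2,5-diol | CC(C)(O)/C=C/C(C)(C)O | intermediate
3 | (E)-2,5-dimethylhexa-1,3,5-triene | C=C(C)/C=C/C(C)=C | intermediate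
4 | but-3-en-2-one (methyl vinyl ketone) | CC(=O)C=C | starting material
5 | 1-[(1R,2S)-4-methyl-2-(prop-1-en-2-yl)cyclohex-3-en-1-yl]ethan-1-one (cis) | CC(=O)[C@@H]1CCC(C)=C[C@@H]1C(C)=C | intermediate
6 | 1-methoxy-2-[cis-4-methyl-2-(prop-1-en-2-yl)cyclohex-3-en-1-yl]prop-1-ene (E/Z mixture; ring configuration of 5; not isolated) | COC=C(C)[C@@H]1CCC(C)=C[C@@H]1C(C)=C | intermediate
7 | 2-[cis-4-methyl-2-(prop-1-en-2-yl)cyclohex-3-en-1-yl]propanal (ring configuration of 5; epimers at C2 of the chain) | O=CC(C)[C@@H]1CCC(C)=C[C@@H]1C(C)=C | intermediate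
8 | 4-[cis-4-methyl-2-(prop-1-en-2-yl)cyclohex-3-en-1-yl]pent-1-yn-3-ol (ring configuration of 5; chain diastereomers) | C#CC(O)C(C)[C@@H]1CCC(C)=C[C@@H]1C(C)=C | intermediate
9 | 4-[cis-4-methyl-2-(prop-1-en-2-yl)cyclohex-3-en-1-yl]pent-1-yn-3-one (ring configuration of 5; epimers at C4 of the chain) | C#CC(=O)C(C)[C@@H]1CCC(C)=C[C@@H]1C(C)=C | intermediate
10 | 4-[1-methyl-5-(prop-1-en-2-yl)-7-oxabicyclo[4.1.0]heptan-4-yl]pent-1-yn-3-one (chain cis to isopropenyl, epoxide oxygen trans to both; epimers at C4 of the chain) | C#CC(=O)C(C)[C@@H]1CC[C@@]2(C)O[C@H]2[C@@H]1C(C)=C | intermediate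
11 | 3,4-epoxy-4,10-secolongipin-7-en-9-one (cis-fused cyclohexane/cycloheptenone, epoxide oxygen cis to the ring-fusion hydrogens; epimers at C10; not isolated) | C1=CC(=O)C(C)[C@@H]2CC[C@@]3(C)O[C@H]3[C@@H]2C1(C)C | intermediate
12 | 3-hydroxylongipin-7-en-9-one (C3–OH anti to C10) | C1=CC(=O)[C@@]2(C)[C@@H]3CC[C@@](C)(O)[C@H]2[C@@H]3C1(C)C | intermediate
13 | longipina-2,7-dien-9-one | C1=CC(=O)[C@@]2(C)[C@@H]3CC=C(C)[C@H]2[C@@H]3C1(C)C | intermediate
14 | longipina-2,7-diene-1,9-dione | C1=CC(=O)[C@@]2(C)[C@@H]3C(=O)C=C(C)[C@H]2[C@@H]3C1(C)C | intermediate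
15 | 7-(4,4,5,5-tetramethyl-1,3,2-dioxaborolan-2-yl)longipin-2-ene-1,9-dione (not isolated) | CC1(C)OB(OC1(C)C)[C@@H]2CC(=O)[C@@]3(C)[C@@H]4C(=O)C=C(C)[C@H]3[C@@H]4C2(C)C | intermediate
16 | 7-hydroxylongipin-2-ene-1,9-dione | O[C@@H]1CC(=O)[C@@]2(C)[C@@H]3C(=O)C=C(C)[C@H]2[C@@H]3C1(C)C | intermediate
17 | (E)-2-methylbut-2-enal (tiglaldehyde) | C/C=C(\C)C=O | starting material
18 | 9-hydroxy-1-oxolongipin-2-en-7-yl (E)-2-methylbut-2-enoate | C/C=C(\C)C(=O)O[C@@H]1C[C@@H](O)[C@@]2(C)[C@@H]3C(=O)C=C(C)[C@H]2[C@@H]3C1(C)C | intermediate
19 | 3-methylbut-2-enoyl chloride | CC(C)=CC(Cl)=O | starting material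
20 | CNP0257816.1 | C/C=C(\C)C(=O)O[C@@H]1C[C@@H](OC(=O)C=C(C)C)[C@@]2(C)[C@@H]3C(=O)C=C(C)[C@H]2[C@@H]3C1(C)C | target

**Totals and risks**

Total step count: 13. Longest linear sequence: 13 steps (1 to 20).

Steps most likely to fail:

1. Step 8 (proposed new method). Hydrogen-atom transfer to the tertiary C6 radical, or conjugate reduction of the ynone, may outrun the slow seven-membered ring closure. In the base stage, O-alkylation or base-induced isomerisation of the epoxide to an allylic alcohol may compete with C-alkylation. The fallback is stepwise, uses known chemistry, sets out from 10 and returns at 12. Markovnikov hydrochlorination of the isopropenyl group (Co(BF4)2·6H2O with a salen-type ligand, TsCl, PhSiH3, EtOH) should give the tertiary chloride F1. The radical is then generated without a fast hydrogen donor (n-Bu3SnH by syringe pump, AIBN, benzene, 80 °C, high dilution) and should cyclise to epoxy enone 11, which is isolated. Compound 11 is condensed with Me2NNH2 to the N,N-dimethylhydrazone F2. Its lithium aza-enolate (LDA, THF, 0 °C) is a purely carbon nucleophile and should open the epoxide to the cyclised hydrazone F3. Mild hydrolysis (aqueous CuCl2, THF) returns ketone 12.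

2. Step 9. Elimination toward the methyl group instead of the ring, or ionisation with rearrangement of the cyclobutylcarbinyl system. The fallback sets out from 12 and returns at 13. The elimination is run under the same non-ionising conditions without regard to regiochemistry, and the exocyclic methylene isomer F4 is not discarded: RhCl3·3H2O (cat.) in EtOH at 70 °C (metal-hydride addition–elimination) should move the double bond into the ring to give the more stable trisubstituted alkene 13.

3. Step 11. Poor facial selectivity at C7 (the substrate gives little bias) or competing borylation of the ring enone. The fallback sets out from 14 and returns at 16. Catalyst-controlled nucleophilic epoxidation of the cycloheptenone (9-amino-9-deoxy-epi-quinine trifluoroacetate salt, aqueous H2O2, dioxane) should give the 7,8-epoxy ketone F5. Reductive cleavage of its Cα–O bond (SmI2, THF/MeOH, −90 °C) then gives β-hydroxy ketone 16.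

**Further compounds**

F1 | step 8 | 4-[5-(2-chloropropan-2-yl)-1-methyl-7-oxabicyclo[4.1.0]heptan-4-yl]pent-1-yn-3-one | C#CC(=O)C(C)[C@@H]1CC[C@@]2(C)O[C@H]2[C@@H]1C(C)(C)Cl
F2 | step 8 | N,N-dimethylhydrazone of epoxy enone 11 | C1=CC(=NN(C)C)C(C)[C@@H]2CC[C@@]3(C)O[C@H]3[C@@H]2C1(C)C
F3 | step 8 | N,N-dimethylhydrazone of 3-hydroxylongipin-7-en-9-one | C1=CC(=NN(C)C)[C@@]2(C)[C@@H]3CC[C@@](C)(O)[C@H]2[C@@H]3C1(C)C
F4 | step 9 | longipina-3(12),7-dien-9-one (exocyclic methylene isomer of 13) | C1=CC(=O)[C@@]2(C)[C@@H]3CCC(=C)[C@H]2[C@@H]3C1(C)C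
F5 | step 11 | 7,8-epoxylongipin-2-ene-1,9-dione | O1[C@@H]2[C@H]1C(=O)[C@@]3(C)[C@@H]4C(=O)C=C(C)[C@H]3[C@@H]4C2(C)C
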